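Its constants are those of an exercise, and the outcome is calculated.

Decide first whether this flask needs a better recipe at all.

solid substrate 15 mM; reagent 30.0 mM; protic impurity 0.750 mM; time 5.0 h

    solid substrate ⇌ dissolved substrate, rate k1*(cs1 - [dissolved substrate]) while solid is left; crystals form when [dissolved substrate] > cs1 (cs1 = 7.6 mM, k1 = 7.07 × 10⁻⁴ s⁻¹)
    dissolved substrate + reagent → target (k2 = 0.0971 L mol⁻¹ s⁻¹)
    solid product ⇌ target, rate k3*(cs3 - [target]) while solid is left; crystals form when [target] > cs3 (cs3 = 6.7 mM, k3 = 0.0325 s⁻¹)
    solid substrate + protic impurity → quenched substrate (k4 = 1.26 L mol⁻¹ s⁻¹)

- target is meant together with its solid product
- solid, in amounts per volume of the solution: solid substrate, solid product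
- at the start none of the solid substrate is in solution
- run time (flask): 5.0 h

* amount of target and solid product together at 5.0 h, in percent of the solid substrate charged
* the change that raises the amount of target and solid product together at 5.0 h, in percent of the solid substrate charged most ("none" if none brings more than 2 percentage points) (epsilon / zeta / alpha / beta / none)
* amount of target and solid product together at 5.0 h, in percent of the solid substrate charged, after epsilon

- epsilon: doubling the dissolution coefficient of step 3, all else as stated
- zeta: doubling the amount of reagent, all else as stated
- alpha: doubling the solubility in step 3, all else as stated
- beta: doubling the solubility in step 1, all else as stated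

**Counting turnovers.** Ask how many charges of solid substrate the flask can turn over in the run. Dissolution into a solution held empty, with [dissolved substrate] kept at nothing, delivers at most 6.45 charges by the end, if the solid never ran out. The reagent pays for 2.00 charges. Call the smaller of these two the turnover number T, the charges that supply and reagent allow within the time: 2.00. Here the reagent sets it, being less than the supply. Speed and loss aside, the charge can finish above one, and below one you expect a yield near T.

**Is that enough?** No: T sees neither speed nor loss. Speed looks harmless in this flask: dissolved substrate has a half-life of 0.066 h by step 2 alone, with reagent as charged, far shorter than the run. Loss is not. The protic impurity has a half-life of 0.611 min against the solid as charged, far shorter than the 46.5 min that step 1 needs to deliver one charge at its top rate. So I take 5.00% of the charge as quenched, and I reckon 95.0% for this flask. Doubling the reagent lifts T further above one. Doubling the solubility of solid substrate leaves T as it is, and the changes to target's crystals do not enter it. I expect no option to pay, so I reckon 95.0% after epsilon too.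

**The forecast.** It says 95%, best change none, and 95% after epsilon, on the ground that “faster dissolution or more reagent only speeds up a reaction that already finishes”. My reckoning gives the same values.

**The result.** The simulation gives 95.0%, best change none, and 95.0% after epsilon. With T as the reagent's count, the yield divided by T is the share of reagent spent, so 52.5% should remain. At 5.00 h this flask holds 52% of its reagent.

**Second flask.** With 60 mM of solid substrate, T falls to 0.500, which is the reagent's count, so the reagent is the limiting reagent and you expect about 50.0%. The simulation gives 50.0% there, with 0.030% of the reagent left.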